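| flask | J | L | Z | time |
|---|---|---|---|---|
| red | 80.0 mM | 120 mM | 1.60 mM |  |
| ochre | 48.0 mM | 88.0 mM | 1.60 mM |  |
| green | 80.0 mM | 120 mM | 2.40 mM |  |
| teal | 80.0 mM | 360 mM | 1.60 mM | 13 min |

| run | time / min | [G] / mM |
|---|---|---|
| red run | 0.74 | 3.7 |
| red run | 2.2 | 11.9 |
| red run | 4.3 | 17.0 |
| red run | 6.8 | 20.2 |
| red run | 9.7 | 21.9 |
| red run | 13 | 22.9 |
| ochre run | 0.74 | 2.7 |
| ochre run | 2.2 | 6.0 |
| ochre run | 4.3 | 8.7 |
| ochre run | 6.8 | 10.3 |
| ochre run | 9.7 | 11.1 |
| ochre run | 13 | 12.0 |
| green run | 0.74 | 7.8 |
| green run | 2.2 | 13.5 |
| green run | 4.3 | 21.0 |
| green run | 6.8 | 24.7 |
| green run | 9.7 | 26.6 |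
| green run | 13 | 27.1 |

(readings scatter by 0.8 mM)

- Overall: J + L -> G, with Z as catalyst.
- Constant volume, constant temperature.
- What is held in complexes is read along with the free species.
- "The second partner" is L.
- An order is taken over about fifteen percent of the charge, up and down.

1. order of the initial rate in [Z], near the charge of the red run, the rate being that where two percent of its J are G
2. G in the teal run at 13 min, as a share of the J charged

- Start from two rate constants, read off the runs as times. In the red run G reaches 22.9 mM by 13 min, and taking that as its level, the gap to it shrinks with a constant of 0.315 /min, a settling time of 3.17 min.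
- So the red rate starts near 7.21 mM/min and falls by a factor e for each settling time; the rate summed over the run is that start rate times the settling time, which is the level again.
- Divide the red start rate by the J charged and you have the making constant, pseudo-first-order in J: 0.0903 /min, or 11.1 min as a time.
- I read the rest of the slowing as a leak constant, the rate per J at which J goes without giving G: 0.225 /min, or 4.44 min as a time. In the red run the leak reads faster than the making.
- Your rule for the end is then a selectivity: with both constants held steady through a run, the share of J reaching G is the making constant over the sum of making and leak.
- The same reckoning gives a leak of 0.225 /min in the ochre run and 0.229 /min in the green run, about the red value, so I hold it fixed.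
- The making constant does move: 0.0751 /min in ochre and 0.117 /min in green.
- As readings, with the scatter of 0.8 mM weighing on the ochre level, these give me an order in Z of 0.649 from green against red. The ochre run differs from the red in both J and L, so with the making constant taken as free of J, they give me an order in L of 0.595.
- For the teal run I scale the red making constant by the order in L to 0.174 /min, keep the leak, and get 43.3% of the J charged at 13 min.
- The forecast stands higher than both my figures: 60% for teal (range 48% to 71%) and 0.8 for the order in Z (range 0.5 to 1.05), with the view that “the catalyst probably dies or is inhibited as the run proceeds”.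
- The teal run gives 44.8% of its J as G at 13 min, and the order in Z is 0.82.

    2 Z ⇌ Z2, settled at all times (175.0 /M)
    Z + J + L → G + Z (1554 /M²/min)
    J → Qe (0.1980 /min)
    2 L ⇌ L2, settled at all times (14.80 /M)

- Where two percent of the red J have turned, the green run goes 1.4 times as fast as the red run, at 8.9 mM/min. With the leak constant, and the teal share taken as the end of that run, the rule asks for a making constant of 0.183 /min, which is 2.02 times the red one for a charge of L 3.00 times the red. In the green run, that rate per J charged is 0.111 /min, so the rule gives a share of 33.0%, and the reading at 13 min is 33.9%.

The numbers in the tables come from a simulation from invented constants.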